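**Plan**
Core numbering (2-oxabicyclo[3.3.1]nonan-3-one): C-1 O-bearing bridgehead, O-2, C-3 lactone C=O, C-4 CH2, C-5 quaternary bridgehead, C-6 CH–CMe2CO2H, C-7 CHOH, C-8 CH2, C-9 CH carrying the side chain C-1' to C-5'.
Cuts: CO2H from a silylethyl ester; the C-1' and C-7 carbinols from ketones; C-1'–C-2' from an acyl imidazole and a sulfone carbanion; then C-3–C-4 and C-9–C-1 together (with O-2–C-3).
Enabling feature: C-4 and C-9 both hang on quaternary C-5, so the lactone plus a carboxyl at C-9 is a 3,3-disubstituted glutaric anhydride aldol-lactonised onto a methyl ketone, and that anhydride is a gem-dimethyl acid plus CO.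
Forward: cross-metathesis, Ireland–Claisen rearrangement and an acetone aldol give an open chain; one operation closes the carbocycle and the lactone; side chain, redox corrections and deprotection follow.
Stereochemistry: C-6 from (R)-but-3-en-2-ol by 1,3-chirality transfer; C-5, C-9 and C-1 in the key step under control of C-6; C-7 by exo hydride attack after a temporary (S)-silyloxy group from a D-proline aldol; C-3' from a palladium-catalysed DYKAT of isoprene monoxide; C-1' by CBS reduction.

Key step: step 9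

Remark: the free 7-hydroxy acid and the tertiary lactone of the target are assumed to survive neutral work-up without relactonisation, as in the isolated natural product; strongly basic or acidic conditions are therefore avoided from step 16 on.

Step 1
Reactants: 1 methyl 3,3-dimethylpent-4-enoate; 2 (R)-but-3-en-2-ol
Product: 3 methyl (4E,6R)-6-hydroxy-3,3-dimethylhept-4-enoate
Conditions: second-generation Hoveyda–Grubbs catalyst (5 mol %), 1 (3 equiv), 1,4-benzoquinone (10 mol %), CH2Cl2, 40 °C
Reagents that add atoms: none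
Why: Olefin cross-metathesis, in which the vinyl group next to the quaternary carbon does not homodimerise and should couple with the allylic alcohol to the E alkene, the carbinol stereocentre of 2 being untouched.

Step 2
Reactants: 3 methyl (4E,6R)-6-hydroxy-3,3-dimethylhept-4-enoate
Product: 4 methyl (4E,6R)-6-(isobutyryloxy)-3,3-dimethylhept-4-enoate
Conditions: isobutyryl chloride, pyridine, DMAP (cat.), CH2Cl2, 0 °C to rt
Reagents that add atoms: isobutyryl chloride, CC(C)C(Cl)=O
Why: DMAP-catalysed acylation of the secondary allylic alcohol, which touches no stereocentre.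

Step 3
Reactants: 4 methyl (4E,6R)-6-(isobutyryloxy)-3,3-dimethylhept-4-enoate
Product: 7 (3R,4E)-3-(4-methoxy-2-methyl-4-oxobutan-2-yl)-2,2-dimethylhex-4-enoic acid, via bis-silyl ketene acetal 5 (not isolated), via silyl ester 6 (not isolated)
Conditions: LiN(iPr)2 (2.3 equiv), Me3SiCl (2.6 equiv), THF, −78 °C, then 65 °C; aq. HCl
Reagents that add atoms: none
Why: Ireland–Claisen rearrangement, in which the tetrasubstituted ketene acetal (no enolate geometry to control) and the E alkene pass through a chair with the carbinol methyl equatorial, so the C–O stereocentre is relayed suprafacially to the new (R)-CH between the two quaternary carbons and the new alkene is E; the second ketene acetal is a spectator that returns the methyl ester on hydrolysis.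

Step 4
Reactants: 7 (3R,4E)-3-(4-methoxy-2-methyl-4-oxobutan-2-yl)-2,2-dimethylhex-4-enoic acid
Product: 8 2-(trimethylsilyl)ethyl (3R,4E)-3-(4-methoxy-2-methyl-4-oxobutan-2-yl)-2,2-dimethylhex-4-enoate
Conditions: 2-(trimethylsilyl)ethyl 2,2,2-trichloroacetimidate (2 equiv), toluene, 100 °C
Reagents that add atoms: 2-(trimethylsilyl)ethyl 2,2,2-trichloroacetimidate, C[Si](C)(C)CCOC(=N)C(Cl)(Cl)Cl
Why: Trichloroacetimidate esterification, which alkylates the carboxyl oxygen and so avoids attack at the crowded α,α-dimethyl carbonyl group.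

Step 5
Reactants: 8 2-(trimethylsilyl)ethyl (3R,4E)-3-(4-methoxy-2-methyl-4-oxobutan-2-yl)-2,2-dimethylhex-4-enoate
Product: 9 1-methyl 6-[2-(trimethylsilyl)ethyl] (4R)-4-formyl-3,3,5,5-tetramethylhexanedioate
Conditions: K2OsO4·2H2O (2 mol %), NaIO4 (4 equiv), 2,6-lutidine, dioxane/H2O, rt
Reagents that add atoms: sodium periodate (oxygen source with the osmium catalyst), [Na+].[O-]I(=O)(=O)=O
Why: Lemieux–Johnson cleavage (osmylation then periodate scission) of the only alkene should unmask the aldehyde, whose α-stereocentre sits between two quaternary carbons and should not epimerise under the buffered conditions.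

Step 6
Reactants: 9 1-methyl 6-[2-(trimethylsilyl)ethyl] (4R)-4-formyl-3,3,5,5-tetramethylhexanedioate
Product: 10 1-methyl 6-[2-(trimethylsilyl)ethyl] (4R)-4-[(1S)-1-hydroxy-3-oxobutyl]-3,3,5,5-tetramethylhexanedioate
Conditions: D-proline (30 mol %), acetone/DMSO (1:4), rt
Reagents that add atoms: acetone, CC(C)=O
Why: Proline-catalysed direct aldol reaction (enamine catalysis) of acetone with an aldehyde that cannot self-condense, D-proline setting the (S)-carbinol by catalyst control.

Step 7
Reactants: 10 1-methyl 6-[2-(trimethylsilyl)ethyl] (4R)-4-[(1S)-1-hydroxy-3-oxobutyl]-3,3,5,5-tetramethylhexanedioate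
Product: 11 1-methyl 6-[2-(trimethylsilyl)ethyl] (4R)-4-[(1S)-1-(tert-butyldimethylsilyloxy)-3-oxobutyl]-3,3,5,5-tetramethylhexanedioate
Conditions: TBSOTf, 2,6-lutidine, CH2Cl2, −78 °C
Reagents that add atoms: tert-butyldimethylsilyl triflate, CC(C)(C)[Si](C)(C)OS(=O)(=O)C(F)(F)F
Why: O-silylation with the silyl triflate at low temperature, which should be faster than enol silylation of the methyl ketone.

Step 8
Reactants: 11 1-methyl 6-[2-(trimethylsilyl)ethyl] (4R)-4-[(1S)-1-(tert-butyldimethylsilyloxy)-3-oxobutyl]-3,3,5,5-tetramethylhexanedioate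
Product: 12 (4R)-4-[(1S)-1-(tert-butyldimethylsilyloxy)-3-oxobutyl]-3,3,5,5-tetramethyl-6-oxo-6-[2-(trimethylsilyl)ethoxy]hexanoic acid
Conditions: LiOH·H2O, THF/H2O, 0 °C; then 1 M HCl
Reagents that add atoms: lithium hydroxide, [Li+].[OH-]
Why: Saponification should select the unhindered CH2CO2Me ester over the shielded α,α-dimethyl ester, and the cold conditions should spare the β-silyloxy ketone from elimination.

Step 9
Reactants: 12 (4R)-4-[(1S)-1-(tert-butyldimethylsilyloxy)-3-oxobutyl]-3,3,5,5-tetramethyl-6-oxo-6-[2-(trimethylsilyl)ethoxy]hexanoic acid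
Product: 14 (1S,5R,6R,7S,9R)-7-(tert-butyldimethylsilyloxy)-1,5-dimethyl-6-{2-methyl-1-oxo-1-[2-(trimethylsilyl)ethoxy]propan-2-yl}-3-oxo-2-oxabicyclo[3.3.1]nonane-9-carboxylic acid, via glutaric anhydride 13 (not isolated)
Conditions: Pd(OAc)2 (10 mol %), N-acetyl-β-alanine-type ligand (20 mol %), AgOAc (2.5 equiv), K2HPO4, CO (1 atm), (CF3)2CHOH, 80 °C; then evaporate, ZnCl2, Et3N, CH2Cl2, 0 °C to rt; aq. citric acid
Reagents that add atoms: carbon monoxide, [C-]#[O+]
Why: Proposed new method: The carboxylate of 12 should direct divalent palladium to a γ-methyl C–H bond of the gem-dimethyl group (six-membered palladacycle; either methyl gives the same product), CO inserts and C–O reductive elimination closes anhydride 13, in which C-5 carries two identical CH2C(=O) arms; zinc enolisation of one arm then gives an aldol addition to the tethered methyl ketone and the new alkoxide opens the anhydride at the carbonyl of the other arm. The closest known reaction types are the Pd-catalysed C(sp3)–H carbonylation of free aliphatic acids to cyclic anhydrides (with γ-C–H activation of β-quaternary acids) and the Fittig–Perkin/Stobbe aldol–lactonisation of cyclic anhydrides with ketones; their union in one flask and the desymmetrisation are new. The carbocycle closes by a 6-(enolexo)-exo-trig aldol (C-9–C-1) and the lactone by a 6-exo-trig acyl transfer (O-2–C-3) that needs the CH2 arm and the alkoxide 1,3-diaxial. C-5 is set by desymmetrisation, because only the chair with the CMe2CO2R group at C-6 and the silyloxy group at C-7 equatorial places one arm axial for lactonisation, so C-6 decides which arm becomes C-4 and which C-9; C-9 follows from the cis ring fusion that the anhydride tether enforces, and C-1 from the reversibility of the aldol, since only the alkoxide syn to the axial arm is trapped. The step needs enolisation of the anhydride rather than C-acylation by the ketone enolate or β-elimination of the silyloxy group, which the soft ZnCl2/Et3N enolisation and the irreversible opening of the anhydride should secure.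

Step 10
Reactants: 15 rac-2-methyl-2-vinyloxirane
Product: 16 (S)-2-methylbut-3-ene-1,2-diol
Conditions: Pd2(dba)3·CHCl3 (1 mol %), (R,R)-DACH-naphthyl Trost ligand (3 mol %), Et3B (1 mol %), NaHCO3, CH2Cl2/H2O, rt
Reagents that add atoms: water, O
Why: Palladium-catalysed dynamic kinetic asymmetric allylic substitution, in which the racemic vinyl epoxide gives interconverting π-allyl complexes and hydrogencarbonate is delivered to the tertiary terminus under ligand control, the carbonate then losing CO2 to the (S)-diol.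

Step 11
Reactants: 16 (S)-2-methylbut-3-ene-1,2-diol
Product: 17 (S)-2-hydroxy-2-methylbut-3-en-1-yl 4-methylbenzenesulfonate
Conditions: TsCl (1.05 equiv), pyridine, CH2Cl2, 0 °C
Reagents that add atoms: 4-methylbenzenesulfonyl chloride, Cc1ccc(cc1)S(Cl)(=O)=O
Why: Selective sulfonylation of the primary hydroxyl group, the tertiary one being too hindered to react.

Step 12
Reactants: 17 (S)-2-hydroxy-2-methylbut-3-en-1-yl 4-methylbenzenesulfonate
Product: 18 (S)-2-methyl-1-(phenylsulfonyl)but-3-en-2-ol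
Conditions: PhSO2Na, Bu4NI (cat.), DMF, 80 °C
Reagents that add atoms: sodium benzenesulfinate, [Na+].[O-]S(=O)c1ccccc1
Why: S-alkylation of the sulfinate (SN2 at the CH2 carbon) gives the sulfone without involving the tertiary stereocentre.

Step 13
Reactants: 14 bicyclic lactone acid from step 9; 18 (S)-2-methyl-1-(phenylsulfonyl)but-3-en-2-ol
Product: 21 2-(trimethylsilyl)ethyl ester of the 9-[(3S)-3-hydroxy-3-methyl-2-(phenylsulfonyl)pent-4-enoyl] lactone (C-2' epimers), via acyl imidazole 19 (not isolated), via dilithiated sulfone 20 (not isolated)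
Conditions: 14, carbonyldiimidazole, THF, rt; 18 (3.2 equiv), n-BuLi (6.4 equiv), THF, −78 °C; combine at −78 °C; aq. NH4Cl
Reagents that add atoms: none
Why: C-acylation of a sulfone-stabilised carbanion (β-keto sulfone synthesis), the acyl imidazole being far more electrophilic than the hindered lactone and ester, with the stereocentres of both partners retained.

Step 14
Reactants: 21 β-keto sulfone from step 13
Product: 22 2-(trimethylsilyl)ethyl 2-[(1S,5R,6R,7S,9R)-7-(tert-butyldimethylsilyloxy)-9-[(3R)-3-hydroxy-3-methylpent-4-enoyl]-1,5-dimethyl-3-oxo-2-oxabicyclo[3.3.1]nonan-6-yl]-2-methylpropanoate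
Conditions: SmI2 (3 equiv), THF/MeOH, −78 °C
Reagents that add atoms: none
Why: Reductive desulfonylation of a β-keto sulfone by single-electron transfer, the enolate being protonated at C-2' so that no stereocentre of the core is touched.

Step 15
Reactants: 22 silyl-protected β-hydroxy ketone from step 14
Product: 23 2-(trimethylsilyl)ethyl 2-[(1S,5R,6R,7S,9R)-7-hydroxy-9-[(3R)-3-hydroxy-3-methylpent-4-enoyl]-1,5-dimethyl-3-oxo-2-oxabicyclo[3.3.1]nonan-6-yl]-2-methylpropanoate
Conditions: HF·pyridine, pyridine, THF, 0 °C to rt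
Reagents that add atoms: none
Why: Desilylation with buffered HF should remove the secondary silyl ether while leaving the silylethyl ester, the lactone and the β-hydroxy ketone intact.

Step 16
Reactants: 23 7-hydroxy compound from step 15
Product: 24 2-(trimethylsilyl)ethyl 2-[(1S,5R,6R,9R)-9-[(3R)-3-hydroxy-3-methylpent-4-enoyl]-1,5-dimethyl-3,7-dioxo-2-oxabicyclo[3.3.1]nonan-6-yl]-2-methylpropanoate
Conditions: Dess–Martin periodinane, NaHCO3, CH2Cl2, 0 °C to rt
Reagents that add atoms: none
Why: Dess–Martin oxidation of the only secondary alcohol under buffered, non-basic conditions, the tertiary alcohol being inert and C-6 already holding its bulky group equatorial.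

Step 17
Reactants: 24 diketone from step 16
Product: 25 2-(trimethylsilyl)ethyl 2-[(1S,5R,6R,7R,9R)-7-hydroxy-9-[(3R)-3-hydroxy-3-methylpent-4-enoyl]-1,5-dimethyl-3-oxo-2-oxabicyclo[3.3.1]nonan-6-yl]-2-methylpropanoate
Conditions: NaBH4, CeCl3·7H2O, MeOH/THF, −78 °C
Reagents that add atoms: none
Why: Borohydride reduction under steric approach control (Luche conditions), in which the endo face of the ring ketone is blocked by the lactone bridge so that hydride should enter from the exo face and give the axial (7R)-alcohol, while the far more hindered side-chain ketone is left.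

Step 18
Reactants: 25 7-hydroxy ketone from step 17
Product: 26 2-(trimethylsilyl)ethyl 2-[(1S,5R,6R,7R,9S)-9-[(1S,3R)-1,3-dihydroxy-3-methylpent-4-enyl]-7-hydroxy-1,5-dimethyl-3-oxo-2-oxabicyclo[3.3.1]nonan-6-yl]-2-methylpropanoate
Conditions: (R)-2-methyl-CBS-oxazaborolidine (30 mol %), catecholborane, toluene, −40 °C to 0 °C; MeOH
Reagents that add atoms: none
Why: Corey–Bakshi–Shibata reduction, in which the (R)-oxazaborolidine distinguishes the bulky bicyclic substituent from the CH2 group and should deliver hydride to give the (1'S)-carbinol by catalyst control.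

Step 19
Reactants: 26 silylethyl ester from step 18
Product: 27 2-[(1S,5R,6R,7R,9S)-9-[(1S,3R)-1,3-dihydroxy-3-methylpent-4-enyl]-7-hydroxy-1,5-dimethyl-3-oxo-2-oxabicyclo[3.3.1]nonan-6-yl]-2-methylpropanoic acid (target)
Conditions: Bu4NF, AcOH (1:1), THF, 0 °C to rt; pH 4 buffer
Reagents that add atoms: none
Why: Fluoride-induced fragmentation of the 2-(trimethylsilyl)ethyl ester (loss of ethene and Me3SiF) under buffered conditions should free the acid without hydrolysing or migrating the lactone.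

**Compound list**
1 | methyl 3,3-dimethylpent-4-enoate | C=CC(C)(C)CC(=O)OC | starting material
2 | (R)-but-3-en-2-ol | C[C@@H](O)C=C | starting material
3 | methyl (4E,6R)-6-hydroxy-3,3-dimethylhept-4-enoate | COC(=O)CC(C)(C)/C=C/[C@@H](C)O | intermediate
4 | methyl (4E,6R)-6-(isobutyryloxy)-3,3-dimethylhept-4-enoate | COC(=O)CC(C)(C)/C=C/[C@@H](C)OC(=O)C(C)C | intermediate
5 | bis-silyl ketene acetal of 4 (isobutyrate as 2-methyl-1-(trimethylsilyloxy)prop-1-enyl ether; methyl ester as 1-methoxy-1-(trimethylsilyloxy)alkene of either geometry) | COC(O[Si](C)(C)C)=CC(C)(C)/C=C/[C@@H](C)OC(O[Si](C)(C)C)=C(C)C | intermediate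
6 | trimethylsilyl (3R,4E)-3-[4-methoxy-2-methyl-4-(trimethylsilyloxy)but-3-en-2-yl]-2,2-dimethylhex-4-enoate | C/C=C/[C@H](C(C)(C)C=C(OC)O[Si](C)(C)C)C(C)(C)C(=O)O[Si](C)(C)C | intermediate
7 | (3R,4E)-3-(4-methoxy-2-methyl-4-oxobutan-2-yl)-2,2-dimethylhex-4-enoic acid | C/C=C/[C@H](C(C)(C)CC(=O)OC)C(C)(C)C(=O)O | intermediate
8 | 2-(trimethylsilyl)ethyl (3R,4E)-3-(4-methoxy-2-methyl-4-oxobutan-2-yl)-2,2-dimethylhex-4-enoate | C/C=C/[C@H](C(C)(C)CC(=O)OC)C(C)(C)C(=O)OCC[Si](C)(C)C | intermediate
9 | 1-methyl 6-[2-(trimethylsilyl)ethyl] (4R)-4-formyl-3,3,5,5-tetramethylhexanedioate | O=C[C@H](C(C)(C)CC(=O)OC)C(C)(C)C(=O)OCC[Si](C)(C)C | intermediate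
10 | 1-methyl 6-[2-(trimethylsilyl)ethyl] (4R)-4-[(1S)-1-hydroxy-3-oxobutyl]-3,3,5,5-tetramethylhexanedioate | CC(=O)C[C@H](O)[C@H](C(C)(C)CC(=O)OC)C(C)(C)C(=O)OCC[Si](C)(C)C | intermediate
11 | 1-methyl 6-[2-(trimethylsilyl)ethyl] (4R)-4-[(1S)-1-(tert-butyldimethylsilyloxy)-3-oxobutyl]-3,3,5,5-tetramethylhexanedioate | CC(=O)C[C@H](O[Si](C)(C)C(C)(C)C)[C@H](C(C)(C)CC(=O)OC)C(C)(C)C(=O)OCC[Si](C)(C)C | intermediate
12 | (4R)-4-[(1S)-1-(tert-butyldimethylsilyloxy)-3-oxobutyl]-3,3,5,5-tetramethyl-6-oxo-6-[2-(trimethylsilyl)ethoxy]hexanoic acid | CC(=O)C[C@H](O[Si](C)(C)C(C)(C)C)[C@H](C(C)(C)CC(=O)O)C(C)(C)C(=O)OCC[Si](C)(C)C | intermediate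
13 | 2-(trimethylsilyl)ethyl (3R,4S)-4-(tert-butyldimethylsilyloxy)-2,2-dimethyl-3-(4-methyl-2,6-dioxotetrahydro-2H-pyran-4-yl)-6-oxoheptanoate | CC(=O)C[C@H](O[Si](C)(C)C(C)(C)C)[C@H](C1(C)CC(=O)OC(=O)C1)C(C)(C)C(=O)OCC[Si](C)(C)C | intermediate
14 | (1S,5R,6R,7S,9R)-7-(tert-butyldimethylsilyloxy)-1,5-dimethyl-6-{2-methyl-1-oxo-1-[2-(trimethylsilyl)ethoxy]propan-2-yl}-3-oxo-2-oxabicyclo[3.3.1]nonane-9-carboxylic acid | OC(=O)[C@@H]1[C@]2(C)CC(=O)O[C@@]1(C)C[C@H](O[Si](C)(C)C(C)(C)C)[C@H]2C(C)(C)C(=O)OCC[Si](C)(C)C | intermediate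
15 | rac-2-methyl-2-vinyloxirane (isoprene monoxide, racemate) | C=CC1(C)CO1 | starting material
16 | (S)-2-methylbut-3-ene-1,2-diol | C=C[C@](C)(O)CO | intermediate
17 | (S)-2-hydroxy-2-methylbut-3-en-1-yl 4-methylbenzenesulfonate | C=C[C@](C)(O)COS(=O)(=O)c1ccc(C)cc1 | intermediate
18 | (S)-2-methyl-1-(phenylsulfonyl)but-3-en-2-ol | C=C[C@](C)(O)CS(=O)(=O)c1ccccc1 | intermediate
19 | 1-acylimidazole of acid 14 | O=C(n1ccnc1)[C@@H]1[C@]2(C)CC(=O)O[C@@]1(C)C[C@H](O[Si](C)(C)C(C)(C)C)[C@H]2C(C)(C)C(=O)OCC[Si](C)(C)C | intermediate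
20 | O,C-dilithio derivative of sulfone 18 | C=C[C@](C)(O[Li])C([Li])S(=O)(=O)c1ccccc1 | intermediate
21 | 2-(trimethylsilyl)ethyl 2-[(1S,5R,6R,7S,9R)-7-(tert-butyldimethylsilyloxy)-9-[(3S)-3-hydroxy-3-methyl-2-(phenylsulfonyl)pent-4-enoyl]-1,5-dimethyl-3-oxo-2-oxabicyclo[3.3.1]nonan-6-yl]-2-methylpropanoate (both C-2' epimers) | C=C[C@](C)(O)C(S(=O)(=O)c1ccccc1)C(=O)[C@@H]1[C@]2(C)CC(=O)O[C@@]1(C)C[C@H](O[Si](C)(C)C(C)(C)C)[C@H]2C(C)(C)C(=O)OCC[Si](C)(C)C | intermediate
22 | 2-(trimethylsilyl)ethyl 2-[(1S,5R,6R,7S,9R)-7-(tert-butyldimethylsilyloxy)-9-[(3R)-3-hydroxy-3-methylpent-4-enoyl]-1,5-dimethyl-3-oxo-2-oxabicyclo[3.3.1]nonan-6-yl]-2-methylpropanoate | C=C[C@](C)(O)CC(=O)[C@@H]1[C@]2(C)CC(=O)O[C@@]1(C)C[C@H](O[Si](C)(C)C(C)(C)C)[C@H]2C(C)(C)C(=O)OCC[Si](C)(C)C | intermediate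
23 | 2-(trimethylsilyl)ethyl 2-[(1S,5R,6R,7S,9R)-7-hydroxy-9-[(3R)-3-hydroxy-3-methylpent-4-enoyl]-1,5-dimethyl-3-oxo-2-oxabicyclo[3.3.1]nonan-6-yl]-2-methylpropanoate | C=C[C@](C)(O)CC(=O)[C@@H]1[C@]2(C)CC(=O)O[C@@]1(C)C[C@H](O)[C@H]2C(C)(C)C(=O)OCC[Si](C)(C)C | intermediate
24 | 2-(trimethylsilyl)ethyl 2-[(1S,5R,6R,9R)-9-[(3R)-3-hydroxy-3-methylpent-4-enoyl]-1,5-dimethyl-3,7-dioxo-2-oxabicyclo[3.3.1]nonan-6-yl]-2-methylpropanoate | C=C[C@](C)(O)CC(=O)[C@@H]1[C@]2(C)CC(=O)O[C@@]1(C)CC(=O)[C@H]2C(C)(C)C(=O)OCC[Si](C)(C)C | intermediate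
25 | 2-(trimethylsilyl)ethyl 2-[(1S,5R,6R,7R,9R)-7-hydroxy-9-[(3R)-3-hydroxy-3-methylpent-4-enoyl]-1,5-dimethyl-3-oxo-2-oxabicyclo[3.3.1]nonan-6-yl]-2-methylpropanoate | C=C[C@](C)(O)CC(=O)[C@@H]1[C@]2(C)CC(=O)O[C@@]1(C)C[C@@H](O)[C@H]2C(C)(C)C(=O)OCC[Si](C)(C)C | intermediate
26 | 2-(trimethylsilyl)ethyl 2-[(1S,5R,6R,7R,9S)-9-[(1S,3R)-1,3-dihydroxy-3-methylpent-4-enyl]-7-hydroxy-1,5-dimethyl-3-oxo-2-oxabicyclo[3.3.1]nonan-6-yl]-2-methylpropanoate | C=C[C@](C)(O)C[C@H](O)[C@@H]1[C@]2(C)CC(=O)O[C@@]1(C)C[C@@H](O)[C@H]2C(C)(C)C(=O)OCC[Si](C)(C)C | intermediate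
27 | 2-[(1S,5R,6R,7R,9S)-9-[(1S,3R)-1,3-dihydroxy-3-methylpent-4-enyl]-7-hydroxy-1,5-dimethyl-3-oxo-2-oxabicyclo[3.3.1]nonan-6-yl]-2-methylpropanoic acid | C=C[C@](C)(O)C[C@H](O)[C@@H]1[C@]2(C)CC(=O)O[C@@]1(C)C[C@@H](O)[C@H]2C(C)(C)C(=O)O | target

**Step count**
Total: 19 steps. Longest linear sequence: 16 steps (steps 1–9 and 13–19); steps 10–12 make the sulfone fragment.

**Steps most likely to fail**

Step 9 (key step). Possible failures: reduction of divalent palladium by CO before C–H cleavage; slow palladation next to the crowded C-6 substituent; enolisation of the methyl ketone in the second stage, leading to C-acylation or β-elimination of the silyloxy group; incomplete discrimination between the two anhydride arms. The fallback sets out from 12, uses known reaction types only and rejoins the route at 14. A Pd(OAc)2/amino acid ligand/Ag2CO3-mediated γ-C(sp3)–H arylation of the free acid with 4-iodoanisole in (CF3)2CHOH should give the γ-(4-methoxyphenyl) acid F1 (either methyl group reacts; the new centre is inconsequential). RuCl3/NaIO4 degradation of the anisyl ring to a carboxyl group should give the 3,3-disubstituted glutaric acid F2, which Ac2O should close to anhydride 13, now isolated. The aldol–lactonisation is then run as a separate step (LiN(SiMe3)2, THF, −78 °C, or ZnCl2/Et3N) to give 14.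

Step 1. Possible failures: slow turnover of the alkene next to the quaternary carbon, homodimerisation of 2, and isomerisation of the allylic alcohol to a ketone by ruthenium hydrides. The fallback sets out from 1 and rejoins at 3. Lemieux–Johnson cleavage (K2OsO4·2H2O, NaIO4) should give methyl 3,3-dimethyl-4-oxobutanoate F3. A Wittig reaction with 1-(triphenylphosphoranylidene)propan-2-one in toluene at 90 °C should give methyl (4E)-3,3-dimethyl-6-oxohept-4-enoate F4. CBS reduction with the (S)-oxazaborolidine and catecholborane should then give the (R)-allylic alcohol 3.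

Step 6. Possible failures: slow enamine addition to the very hindered aldehyde, mismatched double diastereoselection against the α-stereocentre, and retro-aldol or dehydration of the product. The fallback sets out from 9 and rejoins at 11. Asymmetric allylboration with (−)-Ipc2B(allyl) (oxidative work-up) should give the (S)-homoallylic alcohol F5. Silylation with TBSOTf/2,6-lutidine should give its silyl ether F6. Tsuji–Wacker oxidation (PdCl2, CuCl, O2, DMF/H2O) should then give methyl ketone 11.

Further compounds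
F1 | step 9 | (4R)-4-[(1S)-1-(tert-butyldimethylsilyloxy)-3-oxobutyl]-3-(4-methoxybenzyl)-3,5,5-trimethyl-6-oxo-6-[2-(trimethylsilyl)ethoxy]hexanoic acid (either configuration at C-3) | CC(=O)C[C@H](O[Si](C)(C)C(C)(C)C)[C@H](C(C)(Cc1ccc(OC)cc1)CC(=O)O)C(C)(C)C(=O)OCC[Si](C)(C)C
F2 | step 9 | 3-{(3R,4S)-4-(tert-butyldimethylsilyloxy)-2-methyl-6-oxo-1-oxo-1-[2-(trimethylsilyl)ethoxy]heptan-3-yl-2-methyl}-3-methylpentanedioic acid (3-methyl-3-substituted glutaric acid corresponding to anhydride 13) | CC(=O)C[C@H](O[Si](C)(C)C(C)(C)C)[C@H](C(C)(CC(=O)O)CC(=O)O)C(C)(C)C(=O)OCC[Si](C)(C)C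
F3 | step 1 | methyl 3,3-dimethyl-4-oxobutanoate | COC(=O)CC(C)(C)C=O
F4 | step 1 | methyl (4E)-3,3-dimethyl-6-oxohept-4-enoate | COC(=O)CC(C)(C)/C=C/C(C)=O
F5 | step 6 | 1-methyl 6-[2-(trimethylsilyl)ethyl] (4R)-4-[(1S)-1-hydroxybut-3-enyl]-3,3,5,5-tetramethylhexanedioate | C=CC[C@H](O)[C@H](C(C)(C)CC(=O)OC)C(C)(C)C(=O)OCC[Si](C)(C)C
F6 | step 6 | 1-methyl 6-[2-(trimethylsilyl)ethyl] (4R)-4-[(1S)-1-(tert-butyldimethylsilyloxy)but-3-enyl]-3,3,5,5-tetramethylhexanedioate | C=CC[C@H](O[Si](C)(C)C(C)(C)C)[C@H](C(C)(C)CC(=O)OC)C(C)(C)C(=O)OCC[Si](C)(C)C
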